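Whatever the charge, [reagent in the reaction phase] multiplies both the step that makes target and the step that destroys it, so the balance between those two steps rests on [target] and [starting material].

    reagent in the reaction phase ⇌ reagent in the second phase, rate k1*([reagent in the reaction phase] - [reagent in the second phase]/K1) per volume of the first phase (K1 = 1.8, k1 = 0.234 min⁻¹)
    starting material + reagent in the reaction phase → target (k2 = 0.161 M⁻¹ min⁻¹)
    reagent in the reaction phase + target → over-reacted product (k3 = 0.142 M⁻¹ min⁻¹)
    starting material + protic impurity → quenched substrate (k4 = 0.228 M⁻¹ min⁻¹)

| setting | cedar | oak | ash | larch |
|---|---|---|---|---|
| starting material | 0.30 M | 0.30 M | 0.30 M | 0.30 M |
| reagent in the second phase | 0.200 M | 0.300 M | 0.500 M | 0.800 M |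
| protic impurity | 0.150 M | 0.150 M | 0.150 M | 0.150 M |
| time | 50 min | 50 min | 50 min | 50 min |
| volume of the second phase over the first | 0.50 | 0.50 | 0.50 | 0.50 |

- amount of target at the end, in percent of the starting material charged for cedar, oak, ash, larch, in this order
- how that number moves from the first to the last of them (falls all the way / hardly changes / rises, then falls / falls, then rises / rises all the way)

- in the second phase: reagent in the second phase; everything else is in the first
- charges count per volume of the first phase; a concentration in a rate is the amount of a species over the volume of its own phase; every rate counts per litre of the first phase
- "hardly changes" means that all values lie within two and a half points (for a concentration: within two and a half percent of the largest)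
- run time (cedar): 50 min

The decision is how much reagent to charge for the next run of 50 min.

1. Target is made at k2[starting material][reagent in the reaction phase] and lost at k3[target][reagent in the reaction phase]. The reagent cancels, so target stops growing when [target]/[starting material] reaches the crossing ratio k2/k3, the selectivity factor of the two steps: 1.13.

2. The reagent crosses between the phases in about 2.02 min, short against the run. So 52.6% of the reagent present can be taken to stand in the reaction phase.

3. Set the protic impurity aside for now. The crossing then comes at a reagent exposure, [reagent in the reaction phase] summed over time, of 397 M·s. At that point 34.5% of the starting material remains and target stands at 39.0%. Spread over the run, this asks for a mean of 0.132 M in the reaction phase, so the first answer is a charge of 0.251 M.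

4. That answer pretends that no reagent is consumed. Put back in, the steps to the crossing use 0.276 M of reagent, so the flask is short of 0.138 M on average. The second round gives a charge of 0.389 M.

5. The impurity still has to be counted. Reckoned with the charged [protic impurity], it removes starting material at 0.0342 min⁻¹. Reagent spread between the phases as in step 2, with none yet consumed, removes it at 0.0330 min⁻¹, a little slower, so the yield should stay well under the figure in step 3. The next run should be charged near 0.389 M, a charge above that of oak and below that of ash. Placing this charge among the flasks is the short method: it lies inside the range from cedar to larch, so the row is expected to go as follows: rises, then falls.

6. The forecast gives 22%, 25%, 24% and 16%, rises, then falls, holding that “a high charge over-reacts the target during the long run”.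

7. The flasks give 21.8%, 25.3%, 24.9% and 17.2%, rises, then falls, and the row turns at 0.38 M.

Larch ends with [target]/[starting material] at 4.05, far beyond the crossing ratio, and the over-reaction step is the main reason for its poor yield: with that step taken away, larch gives 66.9% instead of 17.2%. Oak ends almost exactly on the crossing ratio of 1.13, with [target]/[starting material] at 1.15 and target at 25.3%.

The constants used here were drawn at random within sensible limits; the rest is arithmetic.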